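**Plan**
- Retrosynthesis cuts last the two C-prenyl bonds, C8–C(quaternary) on ring A and C2'–CH2 on ring B. Both are traced back to plain O-prenyl ethers on O7 and O5' of one flavonol. Earlier cuts are O1–C2 and C3–OH (Algar–Flynn–Oyamada), Cα–Cβ of a chalcone (Claisen–Schmidt), and the chroman ring (aryl propargyl ether).
- Forward order: chroman ring (propargyl Claisen/oxa-6π, then hydrogenation), chalcone, ring C, both C-prenyl groups in one thermal operation, MOM removal.
- Enabling feature on ring A: O7 has ortho C8 free and its para carbon C4a locked in the A/C ring fusion, so its prenyl group stops after one [3,3] shift as the reversed 1,1-dimethylallyl group at C8.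
- Enabling feature on ring B: O5' has ortho C4' occupied by the chroman oxygen, ortho C6' crowded by C1', and para C2' free, so the identical O-prenyl group relays on by a Cope shift and arrives at C2' as the normal prenyl group.
- Stereochemistry: none to set. Stereogenic intermediates (racemic dihydroflavonol, sp3 dienone carbons) are erased by oxidation or tautomerisation.

Key step: step 9

Remark on the chemistry (assumption): the target SMILES has no stereocentre and no configured double bond, so the compound is achiral and "the single enantiomer given" is the compound itself. Abbreviations: prenyl = 3-methylbut-2-en-1-yl; tert-prenyl = 2-methylbut-3-en-2-yl (1,1-dimethylallyl); MOM = methoxymethyl.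

**Route**

Step 1
Reactants: 1 1-(2,4,6-trihydroxyphenyl)ethanone
Product: 2 1-[2,6-dihydroxy-4-(prenyloxy)phenyl]ethanone
Conditions: prenyl bromide (1.05 equiv), K2CO3 (1.1 equiv), acetone, rt
Reagents that add atoms: prenyl bromide (CC(C)=CCBr)
Why: The 4-OH is the only phenol not hydrogen-bonded to the acetyl group and is the most acidic, so one equivalent of base should give the 4-O-prenyl ether by Williamson etherification.

Step 2
Reactants: 2 1-[2,6-dihydroxy-4-(prenyloxy)phenyl]ethanone
Product: 3 1-[2-hydroxy-6-(methoxymethoxy)-4-(prenyloxy)phenyl]ethanone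
Conditions: MOMCl (1.1 equiv), i-Pr2NEt, CH2Cl2, 0 °C
Reagents that add atoms: chloromethyl methyl ether (COCCl)
Why: After one of the two equivalent phenols is capped, the other stays chelated to the ketone and unreactive, so standard MOM protection should stop at the mono-ether and leave the OH needed for ring C.

Step 3
Reactants: 4 3,4-dihydroxybenzaldehyde
Product: 5 3-hydroxy-4-[(2-methylbut-3-yn-2-yl)oxy]benzaldehyde
Conditions: 3-chloro-3-methylbut-1-yne (1.2 equiv), K2CO3 (1.1 equiv), KI (cat.), CuI (cat.), acetone, 60 °C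
Reagents that add atoms: 3-chloro-3-methylbut-1-yne (C#CC(C)(C)Cl)
Why: Copper-catalysed propargylic etherification should occur on the more acidic 4-phenoxide (para to CHO) when only one equivalent of base is present.

Step 4
Reactants: 5 3-hydroxy-4-[(2-methylbut-3-yn-2-yl)oxy]benzaldehyde
Product: 8 8-hydroxy-2,2-dimethyl-2H-chromene-6-carbaldehyde, via allenyl cyclohexadienone 6 (not isolated), via ortho-quinone methide 7 (not isolated)
Conditions: PhNEt2, 190 °C, Ar
Reagents that add atoms: none
Why: Aryl propargyl ether Claisen rearrangement, enolisation/1,5-H shift and oxa-6π electrocyclisation give the 2,2-dimethylchromene, and the ring fusion is unambiguous because the other ortho carbon carries the OH.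

Step 5
Reactants: 8 8-hydroxy-2,2-dimethyl-2H-chromene-6-carbaldehyde
Product: 9 8-hydroxy-2,2-dimethylchromane-6-carbaldehyde
Conditions: H2 (1 atm), 10% Pd/C, Ph2S (cat.), EtOAc, rt
Reagents that add atoms: none
Why: Catalytic hydrogenation over sulfide-moderated Pd/C should saturate the cis-disubstituted styrenic C3=C4 bond much faster than it reduces the electron-rich aryl aldehyde.

Step 6
Reactants: 9 8-hydroxy-2,2-dimethylchromane-6-carbaldehyde
Product: 10 2,2-dimethyl-8-(prenyloxy)chromane-6-carbaldehyde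
Conditions: prenyl bromide (1.2 equiv), K2CO3, DMF, rt
Reagents that add atoms: prenyl bromide (CC(C)=CCBr)
Why: Williamson etherification of the single phenol installs the O-prenyl group that will later travel to C2'.

Step 7
Reactants: 3 1-[2-hydroxy-6-(methoxymethoxy)-4-(prenyloxy)phenyl]ethanone; 10 2,2-dimethyl-8-(prenyloxy)chromane-6-carbaldehyde
Product: 11 (2E)-1-[2-hydroxy-6-(methoxymethoxy)-4-(prenyloxy)phenyl]-3-[2,2-dimethyl-8-(prenyloxy)chroman-6-yl]prop-2-en-1-one
Conditions: KOH (50% aq.), EtOH, rt, Ar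
Reagents that add atoms: none
Why: Claisen–Schmidt aldol condensation of the methyl ketone with the non-enolisable aldehyde should give the (E)-enone under thermodynamic control, and the MOM and prenyl ethers are stable to hydroxide.

Step 8
Reactants: 11 (2E)-1-[2-hydroxy-6-(methoxymethoxy)-4-(prenyloxy)phenyl]-3-[2,2-dimethyl-8-(prenyloxy)chroman-6-yl]prop-2-en-1-one
Product: 13 3-hydroxy-5-(methoxymethoxy)-7-(prenyloxy)-2-[2,2-dimethyl-8-(prenyloxy)chroman-6-yl]-4H-chromen-4-one, via trans-dihydroflavonol 12 (not isolated)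
Conditions: 30% H2O2, 2 M NaOH, MeOH–THF, 0 °C to rt
Reagents that add atoms: hydrogen peroxide (OO)
Why: In the Algar–Flynn–Oyamada reaction the phenoxide closes ring C at Cβ while Cα is oxygenated, giving the racemic trans-dihydroflavonol, which the same alkaline peroxide dehydrogenates to the flavonol (both stereocentres erased); the nucleophilic oxidant should not touch the electron-rich prenyl alkenes, and the B ring carries no ortho substituent at this stage.

Step 9
Reactants: 13 3-hydroxy-5-(methoxymethoxy)-7-(prenyloxy)-2-[2,2-dimethyl-8-(prenyloxy)chroman-6-yl]-4H-chromen-4-one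
Product: 18 3,7-dihydroxy-2-[8-hydroxy-2,2-dimethyl-5-prenylchroman-6-yl]-5-(methoxymethoxy)-8-(tert-prenyl)-4H-chromen-4-one, via A-ring C8 dienone 14 (not isolated), via 8-tert-prenyl phenol 15 (not isolated), via B-ring C6' dienone 16 (not isolated), via B-ring C2' dienone 17 (not isolated)
Conditions: 1,2-dichlorobenzene (degassed, 0.05 M), 180 °C, sealed tube, Ar
Reagents that add atoms: none
Why: Each aryl prenyl ether undergoes a concerted aromatic Claisen [3,3] shift to a dearomatised ortho-cyclohexadienone: on ring A the C8 dienone 14 can only tautomerise (its para carbon C4a is the ring fusion) and gives the reversed 1,1-dimethylallyl phenol 15, whereas on ring B the C6' dienone 16, which holds the tertiary group between C5'=O and the aryl-bearing C1', should pass it on by a Cope [3,3] shift to C2' (dienone 17) and then tautomerise to phenol 18 with the normal prenyl group. The closest known reaction types are the ortho-Claisen rearrangement of 7-O-prenyl flavonoids to 8-(1,1-dimethylallyl) flavonoids and the Claisen–Cope (para-Claisen) relay of aryl prenyl ethers, for example 5-O-prenyl to 8-C-prenyl flavonoids, which proceeds although an ortho hydrogen is present. No ring is closed and no stereocentre is kept, since the sp3 carbons of 14, 16 and 17 are racemic and become sp2 again on tautomerisation. The step needs C8 over C6 on ring A, which the bond fixation of the benzopyranone (higher C7–C8 bond order, as in 7-allyloxychromones) and the unchelated 5-OMOM group should secure; it also needs Cope relay over enolisation on ring B, which the steric compression at C6', the blocked ortho carbon C4' (a [3,3] shift to C4' also funnels to C2') and the aprotic, base-free medium should favour. The two ethers react independently, so the order shown (ring A first) is bookkeeping only.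

Step 10
Reactants: 18 3,7-dihydroxy-2-[8-hydroxy-2,2-dimethyl-5-prenylchroman-6-yl]-5-(methoxymethoxy)-8-(tert-prenyl)-4H-chromen-4-one
Product: 19 Broussoflavonol E
Conditions: 2 M HCl (aq.), MeOH–THF, rt
Reagents that add atoms: none
Why: The 5-OMOM acetal peri to the C4 carbonyl should be cleaved by dilute methanolic acid at room temperature (acetal solvolysis), conditions too mild to protonate the prenyl and 1,1-dimethylallyl alkenes into cyclisation.

**Compound list**

1 | 1-(2,4,6-trihydroxyphenyl)ethanone | CC(=O)c1c(O)cc(O)cc1O | starting material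
2 | 1-{2,6-dihydroxy-4-[(3-methylbut-2-en-1-yl)oxy]phenyl}ethanone | CC(=O)c1c(O)cc(OCC=C(C)C)cc1O | intermediate
3 | 1-{2-hydroxy-6-(methoxymethoxy)-4-[(3-methylbut-2-en-1-yl)oxy]phenyl}ethanone | CC(=O)c1c(O)cc(OCC=C(C)C)cc1OCOC | intermediate
4 | 3,4-dihydroxybenzaldehyde | O=Cc1ccc(O)c(O)c1 | starting material
5 | 3-hydroxy-4-[(2-methylbut-3-yn-2-yl)oxy]benzaldehyde | O=Cc1ccc(OC(C)(C)C#C)c(O)c1 | intermediate
6 | 5-hydroxy-3-(3-methylbuta-1,2-dien-1-yl)-4-oxocyclohexa-1,5-diene-1-carbaldehyde (racemic) | O=CC1=CC(C=C=C(C)C)C(=O)C(O)=C1 | intermediate (not isolated)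
7 | 5-hydroxy-3-(3-methylbut-2-en-1-ylidene)-4-oxocyclohexa-1,5-diene-1-carbaldehyde | O=CC1=CC(=CC=C(C)C)C(=O)C(O)=C1 | intermediate (not isolated)
8 | 8-hydroxy-2,2-dimethyl-2H-chromene-6-carbaldehyde | O=Cc1cc(O)c2OC(C)(C)C=Cc2c1 | intermediate
9 | 8-hydroxy-2,2-dimethylchromane-6-carbaldehyde | O=Cc1cc(O)c2OC(C)(C)CCc2c1 | intermediate
10 | 2,2-dimethyl-8-[(3-methylbut-2-en-1-yl)oxy]chromane-6-carbaldehyde | O=Cc1cc(OCC=C(C)C)c2OC(C)(C)CCc2c1 | intermediate
11 | (2E)-1-{2-hydroxy-6-(methoxymethoxy)-4-[(3-methylbut-2-en-1-yl)oxy]phenyl}-3-{2,2-dimethyl-8-[(3-methylbut-2-en-1-yl)oxy]chroman-6-yl}prop-2-en-1-one | O=C(/C=C/c1cc(OCC=C(C)C)c2OC(C)(C)CCc2c1)c1c(O)cc(OCC=C(C)C)cc1OCOC | intermediate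
12 | (2R*,3R*)-3-hydroxy-5-(methoxymethoxy)-7-[(3-methylbut-2-en-1-yl)oxy]-2-{2,2-dimethyl-8-[(3-methylbut-2-en-1-yl)oxy]chroman-6-yl}chroman-4-one (racemic trans; one enantiomer drawn) | COCOc1cc(OCC=C(C)C)cc2O[C@H](c3cc(OCC=C(C)C)c4OC(C)(C)CCc4c3)[C@@H](O)C(=O)c12 | intermediate (not isolated)
13 | 3-hydroxy-5-(methoxymethoxy)-7-[(3-methylbut-2-en-1-yl)oxy]-2-{2,2-dimethyl-8-[(3-methylbut-2-en-1-yl)oxy]chroman-6-yl}-4H-chromen-4-one | COCOc1cc(OCC=C(C)C)cc2oc(-c3cc(OCC=C(C)C)c4OC(C)(C)CCc4c3)c(O)c(=O)c12 | intermediate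
14 | 3-hydroxy-5-(methoxymethoxy)-8-(2-methylbut-3-en-2-yl)-2-{2,2-dimethyl-8-[(3-methylbut-2-en-1-yl)oxy]chroman-6-yl}-8H-chromene-4,7-dione (racemic at C8) | COCOC1=CC(=O)C(C(C)(C)C=C)C2=C1C(=O)C(O)=C(c1cc(OCC=C(C)C)c3OC(C)(C)CCc3c1)O2 | intermediate (not isolated)
15 | 3,7-dihydroxy-5-(methoxymethoxy)-8-(2-methylbut-3-en-2-yl)-2-{2,2-dimethyl-8-[(3-methylbut-2-en-1-yl)oxy]chroman-6-yl}-4H-chromen-4-one | COCOc1cc(O)c(C(C)(C)C=C)c2oc(-c3cc(OCC=C(C)C)c4OC(C)(C)CCc4c3)c(O)c(=O)c12 | intermediate (not isolated)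
16 | 3,7-dihydroxy-5-(methoxymethoxy)-8-(2-methylbut-3-en-2-yl)-2-[2,2-dimethyl-7-(2-methylbut-3-en-2-yl)-8-oxo-3,4,7,8-tetrahydro-2H-chromen-6-yl]-4H-chromen-4-one (ring-B ortho-dienone, racemic at C6') | COCOc1cc(O)c(C(C)(C)C=C)c2oc(C3=CC4=C(OC(C)(C)CC4)C(=O)C3C(C)(C)C=C)c(O)c(=O)c12 | intermediate (not isolated)
17 | 3,7-dihydroxy-5-(methoxymethoxy)-8-(2-methylbut-3-en-2-yl)-2-[2,2-dimethyl-5-(3-methylbut-2-en-1-yl)-8-oxo-3,4,5,8-tetrahydro-2H-chromen-6-yl]-4H-chromen-4-one (ring-B para-dienone, racemic at C2') | COCOc1cc(O)c(C(C)(C)C=C)c2oc(C3=CC(=O)C4=C(CCC(C)(C)O4)C3CC=C(C)C)c(O)c(=O)c12 | intermediate (not isolated)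
18 | 3,7-dihydroxy-2-[8-hydroxy-2,2-dimethyl-5-(3-methylbut-2-en-1-yl)chroman-6-yl]-5-(methoxymethoxy)-8-(2-methylbut-3-en-2-yl)-4H-chromen-4-one | COCOc1cc(O)c(C(C)(C)C=C)c2oc(-c3cc(O)c4OC(C)(C)CCc4c3CC=C(C)C)c(O)c(=O)c12 | intermediate
19 | Broussoflavonol E, 3,5,7-trihydroxy-2-[8-hydroxy-2,2-dimethyl-5-(3-methylbut-2-en-1-yl)chroman-6-yl]-8-(2-methylbut-3-en-2-yl)-4H-chromen-4-one | C=CC(C)(C)c1c(O)cc(O)c2c(=O)c(O)c(-c3cc(O)c4c(c3CC=C(C)C)CCC(C)(C)O4)oc12 | target

**Step count and risks**

Total step count: 10. Longest linear sequence: 8 steps (4 to 19 through steps 3–10).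

Steps most likely to fail:

1. Step 9 (key step). On ring B, tautomerisation of the C6' ortho-dienone may outrun the Cope relay, leaving a reversed prenyl group at C6'. On ring A, part of the migration may go to C6. Thermal loss of isoprene or cyclisation of the ortho-(1,1-dimethylallyl)phenol may also erode the product. The fallback installs the C2' prenyl group by electrophilic substitution and cross-coupling before ring C is built, and keeps only the single ring-A Claisen rearrangement late. It sets out from 9 and comes back to the route at 19. Phenol 9 is protected (MOMCl, i-Pr2NEt) as 8-(methoxymethoxy)-2,2-dimethylchromane-6-carbaldehyde F1. Bromination para to the alkoxy group (NBS, MeCN) should give 5-bromo-8-(methoxymethoxy)-2,2-dimethylchromane-6-carbaldehyde F2. Stille coupling with tributyl(prenyl)stannane (Pd(PPh3)4, DMF, 90 °C) should give 8-(methoxymethoxy)-2,2-dimethyl-5-prenylchromane-6-carbaldehyde F3. Claisen–Schmidt condensation with 3 gives the chalcone F4, and Algar–Flynn–Oyamada oxidation gives the 7-O-prenyl 5,5'-bis-MOM flavonol F5. Thermal Claisen rearrangement of its single aryl prenyl ether gives the 8-tert-prenyl flavonol F6, and methanolic HCl removes both MOM groups to give 19.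

2. Step 8. The 6'-alkoxy group of the chalcone may divert the oxidative cyclisation toward five-membered closure at Cα (aurone formation), or dehydrogenation of the dihydroflavonol may stall. The fallback closes ring C before the oxygen is introduced, so the aurone mode is not available. It sets out from 11 and comes back at 12. Oxa-Michael cyclisation of 11 (NaOAc, EtOH, reflux) gives the racemic 5-(methoxymethoxy)-7-(prenyloxy)-2-[2,2-dimethyl-8-(prenyloxy)chroman-6-yl]chroman-4-one F7. Its kinetic enolate (LiHMDS, THF, −78 °C) is hydroxylated with 2-(phenylsulfonyl)-3-phenyloxaziridine to give 12, which is then isolated and dehydrogenated to 13 with the alkaline peroxide of step 8.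

3. Step 1. C-Alkylation and over-alkylation of the phloroglucinol nucleus may compete with mono-O-alkylation. The fallback differentiates the phenols by protection before any carbon electrophile is used. It sets out from 1 and comes back at 3. Selective silylation of the unchelated 4-OH (TBSCl, imidazole, DMF) gives 1-{4-[(tert-butyldimethylsilyl)oxy]-2,6-dihydroxyphenyl}ethanone F8. Mono-MOM protection (MOMCl, i-Pr2NEt) gives 1-{4-[(tert-butyldimethylsilyl)oxy]-2-hydroxy-6-(methoxymethoxy)phenyl}ethanone F9. One-pot fluoride desilylation and O-alkylation (CsF, prenyl bromide, DMF) then gives 3.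

Further compounds
F1 | step 9 | 8-(methoxymethoxy)-2,2-dimethylchromane-6-carbaldehyde | O=Cc1cc(OCOC)c2OC(C)(C)CCc2c1
F2 | step 9 | 5-bromo-8-(methoxymethoxy)-2,2-dimethylchromane-6-carbaldehyde | O=Cc1cc(OCOC)c2OC(C)(C)CCc2c1Br
F3 | step 9 | 8-(methoxymethoxy)-2,2-dimethyl-5-(3-methylbut-2-en-1-yl)chromane-6-carbaldehyde | O=Cc1cc(OCOC)c2OC(C)(C)CCc2c1CC=C(C)C
F4 | step 9 | (2E)-1-{2-hydroxy-6-(methoxymethoxy)-4-[(3-methylbut-2-en-1-yl)oxy]phenyl}-3-[8-(methoxymethoxy)-2,2-dimethyl-5-(3-methylbut-2-en-1-yl)chroman-6-yl]prop-2-en-1-one | O=C(/C=C/c1cc(OCOC)c2OC(C)(C)CCc2c1CC=C(C)C)c1c(O)cc(OCC=C(C)C)cc1OCOC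
F5 | step 9 | 3-hydroxy-5-(methoxymethoxy)-2-[8-(methoxymethoxy)-2,2-dimethyl-5-(3-methylbut-2-en-1-yl)chroman-6-yl]-7-[(3-methylbut-2-en-1-yl)oxy]-4H-chromen-4-one | COCOc1cc(OCC=C(C)C)cc2oc(-c3cc(OCOC)c4OC(C)(C)CCc4c3CC=C(C)C)c(O)c(=O)c12
F6 | step 9 | 3,7-dihydroxy-5-(methoxymethoxy)-2-[8-(methoxymethoxy)-2,2-dimethyl-5-(3-methylbut-2-en-1-yl)chroman-6-yl]-8-(2-methylbut-3-en-2-yl)-4H-chromen-4-one | COCOc1cc(O)c(C(C)(C)C=C)c2oc(-c3cc(OCOC)c4OC(C)(C)CCc4c3CC=C(C)C)c(O)c(=O)c12
F7 | step 8 | 5-(methoxymethoxy)-7-[(3-methylbut-2-en-1-yl)oxy]-2-{2,2-dimethyl-8-[(3-methylbut-2-en-1-yl)oxy]chroman-6-yl}chroman-4-one (racemic) | COCOc1cc(OCC=C(C)C)cc2OC(c3cc(OCC=C(C)C)c4OC(C)(C)CCc4c3)CC(=O)c12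
F8 | step 1 | 1-{4-[(tert-butyldimethylsilyl)oxy]-2,6-dihydroxyphenyl}ethanone | CC(=O)c1c(O)cc(O[Si](C)(C)C(C)(C)C)cc1O
F9 | step 1 | 1-{4-[(tert-butyldimethylsilyl)oxy]-2-hydroxy-6-(methoxymethoxy)phenyl}ethanone | CC(=O)c1c(O)cc(O[Si](C)(C)C(C)(C)C)cc1OCOC
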